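Remark on the chemistry: compounds 7, 8 and 9 have an enolisable stereocentre at the carbon between ketone and ester and are handled as racemates; 10 (diastereomer mixture), 11 and 12 have transient stereocentres that vanish when ring A becomes aromatic.

## Analysis of the target

Gymconopin D (15) has no fused or bridged ring system. Three separate benzene rings are joined by a two-carbon chain (ring A C1–CH2–CH2–ring B) and a one-carbon link (ring A C2–CH2–ring C). Ring A is the 1,2,3,5-tetrasubstituted dimethoxybenzene: the 2-arylethyl arm on C1, the 4-hydroxybenzyl arm on C2, methoxy groups on C3 and C5, hydrogen on C4 and C6. Ring B is a 3-hydroxyphenyl group and ring C a 4-hydroxyphenyl group. There is no stereocentre, so the problem is one of regiochemistry only. The sensitive features are the two free phenols (which must stay unmethylated while the ring A oxygens are methylated), the very electron-rich ring A (open to electrophiles at C4 and C6) and the doubly benzylic methylene. The difficulty is the run of three neighbouring substituents C1–C2–C3 on ring A. Two different carbon arms stand side by side, and a late benzylation of a 3,5-dioxygenated bibenzyl would have to choose between C2, C4 and C6 and would tend to run on. The strategy rests on the oxygen atoms at the alternate carbons C3 and C5 with carbon arms at C1 and C2. This is the pattern left by a chain of alternating carbonyl groups that folds by an aldol bond between its second and seventh carbon and loses its carboxyl group, as in bibenzyl biosynthesis. With the chain numbered from the carboxyl carbon (chain C1) to the benzylic carbon next to ring B (chain C9), chain C2 to C6 become ring A C2 to C6 and chain C7 becomes ring A C1. A benzyl group placed on chain C2 before folding therefore ends up as the C2 arm.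

## Retrosynthetic reasoning

**From 15 back to 13.** The aryl–oxygen bonds are handled first. The two free phenols of 15 are traced to the benzyl ethers of 14, removed last by hydrogenolysis, and the two methyl ethers of 14 to the free resorcinol 13. No selective oxygen chemistry is needed: when ring A is formed its two hydroxyls are the only free ones in the molecule, so one exhaustive methylation and one exhaustive debenzylation fix the pattern.

**From 13 back to 9.** Ring A is opened at the C1–C2 bond and a carboxyl carbon is put back on C2, which gives the open-chain triketo ester 9. This is the only ring bond whose formation is an aldol addition of a doubly activated carbon (chain C2, between ketone and ester) to a ketone (chain C7) through a six-membered ring. The other doubly activated carbons, C4 and C6, can reach a ketone only through four-membered rings. The precursor already holds every carbon of ring A and both arms at the correct oxidation level, so one C–C bond completes the skeleton. The forward reaction must do three things: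
- close from C2 to C7, not from C6 onto the ester and not from C8 onto C3;
- accept that C2 becomes quaternary in the adducts 10 and 11;
- expel the ester carbon through acid 12, because a ring with a substituent on C2 can become aromatic only by decarboxylation.

The tert-butyl ester serves both ends: it is a poor acyl donor, which holds back the Claisen mode, and it is removed by acid without any hydrolysis step.

**From 9 back to 8.** The chain C7 ketone is masked as a dioxolane. The chain is assembled with strongly basic carbanions, and a free C7 ketone would make its fragment a β-keto ester that only quenches them. The mask also ensures that 9 exists only just before it is folded.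

**From 8 back to 7 and 4.** The chain is cut between C4 and C5, a Claisen condensation in the forward sense: the terminal carbanion of the dianion of 7 attacks the ester carbonyl of 4. The cut gives two pieces of similar size, each carrying one aryl group and each two steps from purchasable materials. It uses the most nucleophilic site of a β-keto ester dianion and leaves C2 untouched. A cut between C3 and C4 would need a malonyl electrophile whose acidic C–H would be deprotonated instead.

**From 7 back to 5 and 6, and from 4 back to 3, 1 and 2.** The benzyl arm is attached to C2 by ordinary alkylation of β-keto ester 5 with bromide 6. The other piece comes from alkylation of the dianion of 1 at its terminal carbon with bromide 2 (forming the chain C8–C9 bond) to give 3, followed by ketalisation to 4. Both aryl groups thus enter as simple benzylic electrophiles.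

## Alternatives that were turned down

**Alternative 1:** Both bonds of the ethano bridge are cut (ring A C1–Cα and Cβ–ring B C1), so the two bridge carbons come from vinylboronic ester A3.
- Forward key step: the aryllithium from bromide A2 adds to A3 to form a boron ate complex. A palladium catalyst with a chiral ferrocene bisphosphine then couples it with aryl triflate A4. Ring A migrates from boron to Cα as palladium delivers ring B to Cβ, giving the secondary benzylic boronic ester A1. Protodeboronation of A1 would lead to 14.
- For it: it is convergent and modular, and the reaction class is established for aryl migrating groups and aryl triflates. On precedent and on robustness of intermediates it is stronger than the chosen route.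
- Against it: it creates a stereocentre with a costly chiral ligand only to erase it in an extra step. The migrating aryl group bears a bulky ortho benzyl substituent, and its aryllithium sits next to an acidic diarylmethane CH2. Above all, A2 already contains the fully substituted ring A with its benzyl arm, so the real difficulty of the target is moved into making A2 (about three steps).
- Comparison: the step count is similar. The chosen strategy offers instead a ring A whose substitution pattern is made by the key step itself, from acetoacetate feedstock, with no stereocentre made and destroyed.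

**Alternative 2:** Ring A is cut at C4–C5 and C6–C1 and traced to 2-pyrone A6 and ketene acetal A7.
- Forward key step: heating the two gives a Diels–Alder adduct across pyrone C3 and C6. Decarboxylative cycloreversion and loss of one methoxy group as the alcohol then give benzoate A5, whose ester carbon is the future benzylic carbon.
- For it: pyrone–ketene acetal benzannulation is a known reaction type, and its regiochemistry follows from the polarity of the partners. On precedent it is stronger than the chosen key step.
- Against it: the donor methoxy group on A6 deactivates the pyrone towards an electron-rich dienophile, so forcing conditions are expected. A6 must itself be built in several steps. The key step delivers only one of the two arms. Ring C must then be attached to a hindered, doubly ortho-substituted ester by reduction, oxidation, aryl-metal addition and deoxygenation, about four more steps before 14.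
- Comparison: the route is clearly longer. The chosen strategy has both arms in place and at the final oxidation level when the ring closes.

**Alternative 3:** Ring A is cut at C6–C1 and C2–C3 and traced to alkynyl ketone A9 and the ketene-acetal silyloxy diene A10.
- Forward key step: the nucleophilic CH2 terminus of A10 adds to the β-carbon of A9 and the acetal carbon to the α-carbon. Loss of the alcohol and desilylation give the aroyl resorcinol monomethyl ether A8, which holds all carbons of the target.
- For it: both ring bonds form in one convergent step, the regiochemistry is dictated by polarity, and both partners are short to make. On precedent and risk this is the strongest of the three and stronger than the chosen key step.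
- Against it: the benzylic carbon arrives as a diaryl ketone flanked by two ortho substituents and has to be deoxygenated. The two ring A oxygens emerge differentiated although the target needs them alike, so one is methylated separately. A10 is moisture-sensitive and used in excess, and a β-alkyl alkynone is a sluggish dienophile.
- Comparison: the step count is about equal. The chosen strategy offers the correct oxidation level at every carbon with no redox correction, both ring A oxygens treated alike, and a test of the decarboxylative fold on a branched chain; the price is an unproven key step.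

Key step: step 6

## Route

**Step 1**
Reactants: 1 methyl acetoacetate; 2 3-(benzyloxy)benzyl bromide
Product: 3 methyl 5-[3-(benzyloxy)phenyl]-3-oxopentanoate
Conditions: LiN(i-Pr)2 (2.1 equiv), THF, 0 °C; then 2, 0 °C → 23 °C; AcOH quench
Reagents that add atoms: none
Why: Terminal alkylation of an acetoacetate dianion: the second deprotonation creates the more reactive terminal carbanion, which alone displaces the benzylic bromide (SN2) and leaves the carbon between the carbonyls untouched.

**Step 2**
Reactants: 3 methyl 5-[3-(benzyloxy)phenyl]-3-oxopentanoate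
Product: 4 methyl 2-(2-{2-[3-(benzyloxy)phenyl]ethyl}-1,3-dioxolan-2-yl)acetate
Conditions: HOCH2CH2OH (2 equiv), TsOH·H2O (cat.), benzene, reflux, Dean–Stark trap
Reagents that add atoms: ethylene glycol, OCCO
Why: Acid-catalysed ketalisation with azeotropic removal of water; the ketone of a β-keto ester forms the dioxolane while methyl ester and benzyl ether are inert. The ketal removes the acidic C–H that would quench the dianion in step 4.

**Step 3**
Reactants: 5 tert-butyl acetoacetate; 6 4-(benzyloxy)benzyl bromide
Product: 7 tert-butyl 2-[4-(benzyloxy)benzyl]-3-oxobutanoate (racemic)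
Conditions: K2CO3, acetone, reflux (5 in 1.5-fold excess)
Reagents that add atoms: none
Why: Acetoacetic ester C-alkylation with a reactive benzylic bromide; the excess of 5 limits double alkylation. The new stereocentre is enolisable and of no consequence.

**Step 4**
Reactants: 7 tert-butyl 2-[4-(benzyloxy)benzyl]-3-oxobutanoate; 4 methyl 2-(2-{2-[3-(benzyloxy)phenyl]ethyl}-1,3-dioxolan-2-yl)acetate
Product: 8 tert-butyl 2-[4-(benzyloxy)benzyl]-6-(2-{2-[3-(benzyloxy)phenyl]ethyl}-1,3-dioxolan-2-yl)-3,5-dioxohexanoate (racemic)
Conditions: 7 (2 equiv), LiN(i-Pr)2 (4.1 equiv), THF, −78 → 0 °C; then 4 (1 equiv), 0 → 23 °C; AcOH quench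
Reagents that add atoms: none
Why: Crossed Claisen condensation of a β-keto ester dianion with an ester: the terminal carbanion attacks the methyl ester of 4 and forms the chain C4–C5 bond. The second equivalent of dianion takes up the acidic proton of the new diketone, and the tert-butyl ester is too hindered to be attacked.

**Step 5**
Reactants: 8 tert-butyl 2-[4-(benzyloxy)benzyl]-6-(2-{2-[3-(benzyloxy)phenyl]ethyl}-1,3-dioxolan-2-yl)-3,5-dioxohexanoate
Product: 9 tert-butyl 2-[4-(benzyloxy)benzyl]-9-[3-(benzyloxy)phenyl]-3,5,7-trioxononanoate (racemic, mixture of enol forms)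
Conditions: 1 M aq. HCl/THF (1:3), 0 → 23 °C; used at once without chromatography
Reagents that add atoms: water, O
Why: Acid-catalysed hydrolysis of the dioxolane; dilute aqueous acid at or below room temperature should spare the tert-butyl ester and the benzyl ethers. The triketo ester is carried straight into step 6 to limit its handling.

**Step 6**
Reactants: 9 tert-butyl 2-[4-(benzyloxy)benzyl]-9-[3-(benzyloxy)phenyl]-3,5,7-trioxononanoate
Product: 13 4-[4-(benzyloxy)benzyl]-5-{2-[3-(benzyloxy)phenyl]ethyl}benzene-1,3-diol, via aldol adduct 10 (not isolated), via cyclohexenedione ester 11 (not isolated), via cyclohexenedione acid 12 (not isolated)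
Conditions: Cs2CO3 (3 equiv), MeCN, 23 °C; cold 0.5 M aq. HCl wash, solvent change; then CF3CO2H/CH2Cl2 (1:4), 0 → 23 °C, N2 sweep
Reagents that add atoms: none
Why: Proposed new method: Cs2CO3 deprotonates 9 reversibly at chain C4, C6 and C2; the C4 and C6 enolates can reach a ketone only through four-membered rings, whereas the C2 enolate adds to the chain C7 ketone in a 6-(enolendo)-exo-trig aldol closure that forms the ring A C2–C1 bond and gives 10. Adduct 10 is a cyclic 1,3-dione, clearly more acidic than the open-chain diketone units, so its cesium enolate should act as a thermodynamic sink that pulls the reversible aldol forward. Acid then dehydrates the tertiary β-hydroxy ketone to 11 and cleaves the tert-butyl ester to 12; this β-keto acid at a quaternary carbon, which is also the ipso-carboxyl form of a protonated resorcinol, loses CO2 and tautomerises to aromatic 13. The closest known reaction type is the base-mediated aldol cyclisation and aromatisation of unbranched 3,5,7-triketo esters to resorcylates; new here is the substituent on chain C2, so that a quaternary carbon is formed and aromatisation must come from decarboxylation instead of loss of a C2 proton. The selectivity needed is aldol from C2 to C7 over Claisen closure from C6 onto the ester and over aldol from C8 to C3; the first is held back by the tert-butyl ester as a poor acyl donor, the second by the lower acidity of the singly activated C8 and the crowding at C3. The stereocentres of 10, 11 and 12 are transient and are erased on aromatisation, so no stereocontrol is required.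

**Step 7**
Reactants: 13 4-[4-(benzyloxy)benzyl]-5-{2-[3-(benzyloxy)phenyl]ethyl}benzene-1,3-diol
Product: 14 1-{2-[3-(benzyloxy)phenyl]ethyl}-2-[4-(benzyloxy)benzyl]-3,5-dimethoxybenzene
Conditions: (MeO)2SO2 (2.5 equiv), K2CO3, acetone, reflux; aq. NH3 quench
Reagents that add atoms: dimethyl sulfate, COS(=O)(=O)OC
Why: Williamson O-methylation of both phenols; the ring A hydroxyls are the only free ones, so the methyl and benzyl ethers are distributed correctly by construction.

**Step 8**
Reactants: 14 1-{2-[3-(benzyloxy)phenyl]ethyl}-2-[4-(benzyloxy)benzyl]-3,5-dimethoxybenzene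
Product: 15 gymconopin D, 3-{2-[2-(4-hydroxybenzyl)-3,5-dimethoxyphenyl]ethyl}phenol
Conditions: H2 (1 atm), Pd/C (10 wt% palladium on carbon), EtOAc/MeOH, 23 °C
Reagents that add atoms: none
Why: Catalytic hydrogenolysis of the two aryl benzyl ethers; aryl methyl ethers and the diarylmethane and bibenzyl C–C bonds are inert under these conditions.

## Compound list

1 | methyl acetoacetate | COC(=O)CC(C)=O | starting material
2 | 3-(benzyloxy)benzyl bromide | BrCc1cccc(OCc2ccccc2)c1 | starting material
3 | methyl 5-[3-(benzyloxy)phenyl]-3-oxopentanoate | COC(=O)CC(=O)CCc1cccc(OCc2ccccc2)c1 | intermediate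
4 | methyl 2-(2-{2-[3-(benzyloxy)phenyl]ethyl}-1,3-dioxolan-2-yl)acetate | COC(=O)CC1(CCc2cccc(OCc3ccccc3)c2)OCCO1 | intermediate
5 | tert-butyl acetoacetate | CC(=O)CC(=O)OC(C)(C)C | starting material
6 | 4-(benzyloxy)benzyl bromide | BrCc1ccc(OCc2ccccc2)cc1 | starting material
7 | tert-butyl 2-[4-(benzyloxy)benzyl]-3-oxobutanoate (racemic) | CC(=O)C(Cc1ccc(OCc2ccccc2)cc1)C(=O)OC(C)(C)C | intermediate
8 | tert-butyl 2-[4-(benzyloxy)benzyl]-6-(2-{2-[3-(benzyloxy)phenyl]ethyl}-1,3-dioxolan-2-yl)-3,5-dioxohexanoate (racemic) | CC(C)(C)OC(=O)C(Cc1ccc(OCc2ccccc2)cc1)C(=O)CC(=O)CC1(CCc2cccc(OCc3ccccc3)c2)OCCO1 | intermediate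
9 | tert-butyl 2-[4-(benzyloxy)benzyl]-9-[3-(benzyloxy)phenyl]-3,5,7-trioxononanoate (racemic, labile) | CC(C)(C)OC(=O)C(Cc1ccc(OCc2ccccc2)cc1)C(=O)CC(=O)CC(=O)CCc1cccc(OCc2ccccc2)c1 | intermediate
10 | tert-butyl 1-[4-(benzyloxy)benzyl]-2-{2-[3-(benzyloxy)phenyl]ethyl}-2-hydroxy-4,6-dioxocyclohexane-1-carboxylate (diastereomer mixture, racemic, not isolated) | CC(C)(C)OC(=O)C1(Cc2ccc(OCc3ccccc3)cc2)C(=O)CC(=O)CC1(O)CCc1cccc(OCc2ccccc2)c1 | intermediate
11 | tert-butyl 1-[4-(benzyloxy)benzyl]-2-{2-[3-(benzyloxy)phenyl]ethyl}-4,6-dioxocyclohex-2-ene-1-carboxylate (racemic, not isolated) | CC(C)(C)OC(=O)C1(Cc2ccc(OCc3ccccc3)cc2)C(=O)CC(=O)C=C1CCc1cccc(OCc2ccccc2)c1 | intermediate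
12 | 1-[4-(benzyloxy)benzyl]-2-{2-[3-(benzyloxy)phenyl]ethyl}-4,6-dioxocyclohex-2-ene-1-carboxylic acid (racemic, not isolated) | OC(=O)C1(Cc2ccc(OCc3ccccc3)cc2)C(=O)CC(=O)C=C1CCc1cccc(OCc2ccccc2)c1 | intermediate
13 | 4-[4-(benzyloxy)benzyl]-5-{2-[3-(benzyloxy)phenyl]ethyl}benzene-1,3-diol | Oc1cc(O)c(Cc2ccc(OCc3ccccc3)cc2)c(CCc2cccc(OCc3ccccc3)c2)c1 | intermediate
14 | 1-{2-[3-(benzyloxy)phenyl]ethyl}-2-[4-(benzyloxy)benzyl]-3,5-dimethoxybenzene | COc1cc(CCc2cccc(OCc3ccccc3)c2)c(Cc2ccc(OCc3ccccc3)cc2)c(OC)c1 | intermediate
15 | gymconopin D, 3-{2-[2-(4-hydroxybenzyl)-3,5-dimethoxyphenyl]ethyl}phenol | COc1cc(CCc2cccc(O)c2)c(Cc2ccc(O)cc2)c(OC)c1 | target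

## Step count and least certain steps

Total: 8 steps. Longest linear sequence: 7 steps (steps 1, 2, 4, 5, 6, 7, 8, from 1); the other branch (steps 3, 4, 5, 6, 7, 8) has 6.

**Step 6 (key step, proposed new method).** Several processes may divert it:
- In the base stage the hindered C2 enolate may add too slowly, since a quaternary carbon must form between two carbonyl groups. Reversible ring opening would then let aldol closure from C8 onto the C3 ketone or Claisen closure from C6 onto the ester take over.
- In the acid stage the tert-butyl cation may be transferred to the very electron-rich ring A. Dilution and the nitrogen sweep are meant to limit this, and an electron-rich arene can be added as a cation trap.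
- The protonated dienone may expel the 4-benzyloxybenzyl group as a stabilised cation instead of waiting for ester cleavage and decarboxylation.
- Benzyl ethers may be lost slowly in strong acid.

The fallback gives up the branch on chain C2 and uses the fold in its known, unbranched form, at the price of attaching ring C afterwards. It sets out from 4 and 1 and returns to the route at 14, replacing steps 3 to 7 by eight operations:
- The dianion of 1 (LiN(i-Pr)2, THF) is acylated by 4 to methyl 6-(2-{2-[3-(benzyloxy)phenyl]ethyl}-1,3-dioxolan-2-yl)-3,5-dioxohexanoate F1.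
- Dilute aqueous HCl in THF frees methyl 9-[3-(benzyloxy)phenyl]-3,5,7-trioxononanoate F2.
- Cs2CO3 in methanol or dilute aqueous KOH brings about the established aldol cyclisation and aromatisation to methyl 2-{2-[3-(benzyloxy)phenyl]ethyl}-4,6-dihydroxybenzoate F3.
- Dimethyl sulfate and K2CO3 give methyl 2-{2-[3-(benzyloxy)phenyl]ethyl}-4,6-dimethoxybenzoate F4, the same benzoate as A5.
- LiAlH4 reduces it to (2-{2-[3-(benzyloxy)phenyl]ethyl}-4,6-dimethoxyphenyl)methanol F5.
- MnO2 oxidises this to 2-{2-[3-(benzyloxy)phenyl]ethyl}-4,6-dimethoxybenzaldehyde F6.
- 4-(Benzyloxy)phenylmagnesium bromide adds to give [4-(benzyloxy)phenyl](2-{2-[3-(benzyloxy)phenyl]ethyl}-4,6-dimethoxyphenyl)methanol F7.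
- Ionic hydrogenation with triethylsilane and CF3CO2H removes the doubly benzylic hydroxyl and gives 14.

**Step 5.** Under the acid that removes the ketal, the enolised polyketone may cyclise through oxygen (the enol oxygen on chain C3 adding to chain C7, followed by loss of water), because ionisation of the ketal creates an electrophilic C7 next to that enol. Loss of the tert-butyl group and uncontrolled carbon cyclisation on work-up are lesser risks. The fallback carries chain C7 as a protected alcohol and reveals the ketone by a neutral oxidation. It sets out from 3 and returns at 9: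
- NaBH4 reduces 3 to methyl 5-[3-(benzyloxy)phenyl]-3-hydroxypentanoate F8.
- tert-Butyldimethylsilyl chloride and imidazole give methyl 5-[3-(benzyloxy)phenyl]-3-[(tert-butyldimethylsilyl)oxy]pentanoate F9.
- The dianion of 7 is acylated by F9, as in step 4, to tert-butyl 2-[4-(benzyloxy)benzyl]-9-[3-(benzyloxy)phenyl]-7-[(tert-butyldimethylsilyl)oxy]-3,5-dioxononanoate F10.
- HF·pyridine removes the silyl group to give tert-butyl 2-[4-(benzyloxy)benzyl]-9-[3-(benzyloxy)phenyl]-7-hydroxy-3,5-dioxononanoate F11.
- Dess–Martin periodinane with NaHCO3 oxidises F11 to 9.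

**Step 4.** The dianion may act as a base towards ester 4 instead of attacking its carbonyl. The ester enolate can then open the dioxolane by β-elimination, and conversion stalls. The product also consumes dianion by proton transfer, which is why two equivalents are used. The fallback replaces acyl substitution by an aldol addition and an oxidation. It sets out from 4 and returns at 8:
- i-Bu2AlH in CH2Cl2 at −78 °C reduces 4 to 2-(2-{2-[3-(benzyloxy)phenyl]ethyl}-1,3-dioxolan-2-yl)acetaldehyde F12.
- The dianion of 7 adds to F12 at −78 °C to give tert-butyl 2-[4-(benzyloxy)benzyl]-6-(2-{2-[3-(benzyloxy)phenyl]ethyl}-1,3-dioxolan-2-yl)-5-hydroxy-3-oxohexanoate F13 (diastereomer mixture).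
- Dess–Martin periodinane oxidises F13 to 8.

## Further compounds

F1 | step 6 | methyl 6-(2-{2-[3-(benzyloxy)phenyl]ethyl}-1,3-dioxolan-2-yl)-3,5-dioxohexanoate | COC(=O)CC(=O)CC(=O)CC1(CCc2cccc(OCc3ccccc3)c2)OCCO1
F2 | step 6 | methyl 9-[3-(benzyloxy)phenyl]-3,5,7-trioxononanoate | COC(=O)CC(=O)CC(=O)CC(=O)CCc1cccc(OCc2ccccc2)c1
F3 | step 6 | methyl 2-{2-[3-(benzyloxy)phenyl]ethyl}-4,6-dihydroxybenzoate | COC(=O)c1c(O)cc(O)cc1CCc1cccc(OCc2ccccc2)c1
F4 | step 6 | methyl 2-{2-[3-(benzyloxy)phenyl]ethyl}-4,6-dimethoxybenzoate | COC(=O)c1c(CCc2cccc(OCc3ccccc3)c2)cc(OC)cc1OC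
F5 | step 6 | (2-{2-[3-(benzyloxy)phenyl]ethyl}-4,6-dimethoxyphenyl)methanol | COc1cc(OC)c(CO)c(CCc2cccc(OCc3ccccc3)c2)c1
F6 | step 6 | 2-{2-[3-(benzyloxy)phenyl]ethyl}-4,6-dimethoxybenzaldehyde | COc1cc(OC)c(C=O)c(CCc2cccc(OCc3ccccc3)c2)c1
F7 | step 6 | [4-(benzyloxy)phenyl](2-{2-[3-(benzyloxy)phenyl]ethyl}-4,6-dimethoxyphenyl)methanol (racemic) | COc1cc(OC)c(C(O)c2ccc(OCc3ccccc3)cc2)c(CCc2cccc(OCc3ccccc3)c2)c1
F8 | step 5 | methyl 5-[3-(benzyloxy)phenyl]-3-hydroxypentanoate (racemic) | COC(=O)CC(O)CCc1cccc(OCc2ccccc2)c1
F9 | step 5 | methyl 5-[3-(benzyloxy)phenyl]-3-[(tert-butyldimethylsilyl)oxy]pentanoate (racemic) | COC(=O)CC(CCc1cccc(OCc2ccccc2)c1)O[Si](C)(C)C(C)(C)C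
F10 | step 5 | tert-butyl 2-[4-(benzyloxy)benzyl]-9-[3-(benzyloxy)phenyl]-7-[(tert-butyldimethylsilyl)oxy]-3,5-dioxononanoate (diastereomer mixture) | CC(C)(C)OC(=O)C(Cc1ccc(OCc2ccccc2)cc1)C(=O)CC(=O)CC(CCc1cccc(OCc2ccccc2)c1)O[Si](C)(C)C(C)(C)C
F11 | step 5 | tert-butyl 2-[4-(benzyloxy)benzyl]-9-[3-(benzyloxy)phenyl]-7-hydroxy-3,5-dioxononanoate (diastereomer mixture) | CC(C)(C)OC(=O)C(Cc1ccc(OCc2ccccc2)cc1)C(=O)CC(=O)CC(O)CCc1cccc(OCc2ccccc2)c1
F12 | step 4 | 2-(2-{2-[3-(benzyloxy)phenyl]ethyl}-1,3-dioxolan-2-yl)acetaldehyde | O=CCC1(CCc2cccc(OCc3ccccc3)c2)OCCO1
F13 | step 4 | tert-butyl 2-[4-(benzyloxy)benzyl]-6-(2-{2-[3-(benzyloxy)phenyl]ethyl}-1,3-dioxolan-2-yl)-5-hydroxy-3-oxohexanoate (diastereomer mixture) | CC(C)(C)OC(=O)C(Cc1ccc(OCc2ccccc2)cc1)C(=O)CC(O)CC1(CCc2cccc(OCc3ccccc3)c2)OCCO1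
A1 | alternative 1 | 2-{1-[2-(4-benzyloxybenzyl)-3,5-dimethoxyphenyl]-2-[3-(benzyloxy)phenyl]ethyl}-4,4,5,5-tetramethyl-1,3,2-dioxaborolane (one enantiomer drawn) | COc1cc([C@@H](Cc2cccc(OCc3ccccc3)c2)B2OC(C)(C)C(C)(C)O2)c(Cc2ccc(OCc3ccccc3)cc2)c(OC)c1
A2 | alternative 1 | 2-[4-(benzyloxy)benzyl]-1-bromo-3,5-dimethoxybenzene | COc1cc(Br)c(Cc2ccc(OCc3ccccc3)cc2)c(OC)c1
A3 | alternative 1 | 4,4,5,5-tetramethyl-2-vinyl-1,3,2-dioxaborolane | C=CB1OC(C)(C)C(C)(C)O1
A4 | alternative 1 | 3-(benzyloxy)phenyl trifluoromethanesulfonate | O=S(=O)(Oc1cccc(OCc2ccccc2)c1)C(F)(F)F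
A5 | alternative 2 | methyl 2-[2-(3-benzyloxyphenyl)ethyl]-4,6-dimethoxybenzoate | COC(=O)c1c(CCc2cccc(OCc3ccccc3)c2)cc(OC)cc1OC
A6 | alternative 2 | methyl 6-{2-[3-(benzyloxy)phenyl]ethyl}-4-methoxy-2-oxo-2H-pyran-5-carboxylate | COC(=O)C1=C(CCc2cccc(OCc3ccccc3)c2)OC(=O)C=C1OC
A7 | alternative 2 | 1,1-dimethoxyethene | C=C(OC)OC
A8 | alternative 3 | [4-(benzyloxy)phenyl]{2-[2-(3-benzyloxyphenyl)ethyl]-4-hydroxy-6-methoxyphenyl}methanone | COc1cc(O)cc(CCc2cccc(OCc3ccccc3)c2)c1C(=O)c1ccc(OCc2ccccc2)cc1
A9 | alternative 3 | 1-[4-(benzyloxy)phenyl]-5-[3-(benzyloxy)phenyl]pent-2-yn-1-one | O=C(C#CCCc1cccc(OCc2ccccc2)c1)c1ccc(OCc2ccccc2)cc1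
A10 | alternative 3 | 1,1-dimethoxy-3-(trimethylsilyloxy)buta-1,3-diene | COC(OC)=CC(=C)O[Si](C)(C)C
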